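**Strategy.** The cyclohexane (C6–C11, iridal numbering) is disconnected as a β-hydroxy ketone: the C10 carbinol and a C26 carbonyl flank the spiro carbon C11, and C6 is the β-carbon of a C26 enone. A cyclopentanone bearing the exocyclic C11=C6 enone and a pendant C10 methyl ketone is closed by copper-catalysed asymmetric conjugate addition of the C3–C5 alkylzinc to C6, the C11 zinc enolate being trapped by aldol addition to C10. One operation forms the C5–C6 and C10–C11 bonds, the ring and the C6, C10 and C11 stereocentres. Hydroxyl-directed reduction, a cis-lactone across C14/C26 and an aldol–dehydration with a dienal then complete the molecule.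

Key step: step 6

Remark on locants: iridal numbering is used. C1 is the aldehyde carbon, C2 the exocyclic alkene carbon (C25 methyl), C3–C5 the hydroxypropyl chain (C3 = CH2OH). The cyclohexane is C6 (CH), C7 (alkylidene carbon), C8, C9, C10 (carbinol, C27 methyl), C11 (spiro). The cyclopentane is C11, C12, C13, C14, C26 (CHOH). The side chain starts at C15 (bearing C28 = CH2OH) and runs on through C16.

In step 6 the catalyst has to deliver the alkyl group to the C6 face that gives 6R, with the face chosen by the ligand enantiomer.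

Step 1
Reactants: 1 prop-2-yn-1-ol; 2 2-(2-bromoethyl)-2-methyl-1,3-dioxolane
Product: 4 5-(2-methyl-1,3-dioxolan-2-yl)pent-2-yn-1-ol, via dilithio propargyl alkoxide 3 (not isolated)
Conditions: LiNH2 (2.2 equiv), NH3 (l), −33 °C; then 2, THF; NH4Cl
Reagents that add atoms: none
Why: SN2 alkylation of the C,O-dianion of propargyl alcohol at the acetylide carbon by a primary bromide should give the 2-alkyn-1-ol, with the dioxolane masking the future C10 ketone through the organometallic steps.

Step 2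
Reactants: 4 5-(2-methyl-1,3-dioxolan-2-yl)pent-2-yn-1-ol
Product: 6 (2Z)-3-iodo-2-methyl-5-(2-methyl-1,3-dioxolan-2-yl)pent-2-en-1-ol, via chelated alkenylmagnesium alkoxide 5 (not isolated)
Conditions: MeMgBr (4 equiv), CuI (15 mol%), THF, 0 °C → rt; then I2, −20 °C; aq Na2S2O3
Reagents that add atoms: methylmagnesium bromide, C[Mg]Br; iodine, II
Why: Copper-catalysed anti-carbomagnesiation of the propargylic alkoxide puts methyl on the carbon next to CH2O and magnesium on the distal carbon in a five-membered chelate, so iodinolysis with retention should give the tetrasubstituted alkene with iodine cis to CH2OH, which is the C2=C7 geometry of the target.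

Step 3
Reactants: 6 (2Z)-3-iodo-2-methyl-5-(2-methyl-1,3-dioxolan-2-yl)pent-2-en-1-ol
Product: 7 tert-butyl{[(2Z)-3-iodo-2-methyl-5-(2-methyl-1,3-dioxolan-2-yl)pent-2-en-1-yl]oxy}diphenylsilane
Conditions: TBDPSCl, imidazole, DMF, rt
Reagents that add atoms: tert-butyl(chloro)diphenylsilane, CC(C)(C)[Si](Cl)(c1ccccc1)c1ccccc1
Why: Standard silylation of the primary allylic alcohol; the TBDPS ether is chosen because it should survive the aqueous acid of step 5.

Step 4
Reactants: 7 tert-butyl{[(2Z)-3-iodo-2-methyl-5-(2-methyl-1,3-dioxolan-2-yl)pent-2-en-1-yl]oxy}diphenylsilane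
Product: 8 (2Z)-4-[(tert-butyldiphenylsilyl)oxy]-3-methyl-2-[2-(2-methyl-1,3-dioxolan-2-yl)ethyl]but-2-enal
Conditions: Pd(PPh3)4 (5 mol%), CO (3 bar), Bu3SnH (slow addition), THF, 50 °C
Reagents that add atoms: carbon monoxide, [C-]#[O+]
Why: Palladium-catalysed reductive carbonylation (formylation) of the alkenyl iodide proceeds by oxidative addition to zerovalent palladium, CO insertion and hydride transfer from tin, all with retention of the alkene geometry.

Step 5
Reactants: 8 (2Z)-4-[(tert-butyldiphenylsilyl)oxy]-3-methyl-2-[2-(2-methyl-1,3-dioxolan-2-yl)ethyl]but-2-enal; 9 4-(cyclopent-1-en-1-yl)morpholine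
Product: 11 (2E)-2-{(2Z)-4-[(tert-butyldiphenylsilyl)oxy]-3-methyl-2-(3-oxobutyl)but-2-en-1-ylidene}cyclopentan-1-one, via dienamine ketal 10 (not isolated)
Conditions: 9 (1.5 equiv), PhMe, reflux, azeotropic removal of water; then 1 M HCl, THF, rt
Reagents that add atoms: water, O
Why: Enamine aldol condensation with an aldehyde that has no α-hydrogen and a fully substituted β-carbon (only 1,2-attack is open) should give the thermodynamically favoured (E)-alkylidene ketone, and the same acid that hydrolyses the dienamine removes the dioxolane only after the aldehyde is consumed, so no free keto-aldehyde can self-condense.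

Step 6
Reactants: 11 (2E)-2-{(2Z)-4-[(tert-butyldiphenylsilyl)oxy]-3-methyl-2-(3-oxobutyl)but-2-en-1-ylidene}cyclopentan-1-one; 12 tert-butyl(3-iodopropoxy)dimethylsilane
Product: 15 (5R,6S,9Z,10R)-10-{3-[(tert-butyldimethylsilyl)oxy]propyl}-9-{1-[(tert-butyldiphenylsilyl)oxy]propan-2-ylidene}-6-hydroxy-6-methylspiro[4.5]decan-1-one (spiro ketol; iridal descriptors 2Z,6R,10S,11R), via dialkylzinc reagent 13 (not isolated), via zinc enolate 14 (not isolated)
Conditions: 12, Et2Zn (neat), CuI (cat.), 50 °C, then vacuum (gives 13); 11, Cu(OTf)2 (3 mol%), BINOL-derived N,N-bis(1-phenylethyl)phosphoramidite (6 mol%, the unlike BINOL/amine diastereomer, of the handedness required for 15), PhMe, −30 → 0 °C; aq NH4Cl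
Reagents that add atoms: none
Why: The chiral copper–phosphoramidite catalyst transfers a 3-silyloxypropyl group from zinc to C6, the β-carbon of the exocyclic enone, and the C11 zinc enolate so formed adds to the C10 methyl ketone before it can exchange protons. The closest known reaction type is the copper-catalysed tandem conjugate addition–aldol cyclisation of keto-enones with dialkylzincs. The ring closes by a 6-(enolexo)-exo-trig aldol addition that forms C10–C11. C6 is set by the ligand on the (E)-enone face; C11 and C10 follow from C6 through a closed chair in which zinc bridges the enolate and ketone oxygens: allylic 1,3-strain with the cis CH2OSi group keeps the C6 hydrogen in the plane of the tetrasubstituted C2=C7 alkene, so the new chain is axial, which leaves the 1,3-related axial site on C10 to oxygen and not to methyl and puts C26 equatorial, that is 10-OH cis to C26 and to the C5 chain. The step needs 1,4- over 1,6-addition, secured by the fully substituted δ-carbon C2, and a regiodefined C11 enolate, secured by generating it through conjugate addition (an equilibrating base would instead close C9 onto C26).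

Step 7
Reactants: 15 spiro ketol
Product: 16 (5R,6S,9Z,10R)-10-{3-[(tert-butyldimethylsilyl)oxy]propyl}-9-{1-[(tert-butyldiphenylsilyl)oxy]propan-2-ylidene}-6-methyl-6-[(trimethylsilyl)oxy]spiro[4.5]decan-1-one
Conditions: 1-(trimethylsilyl)imidazole, CH2Cl2, rt
Reagents that add atoms: 1-(trimethylsilyl)imidazole, C[Si](C)(C)n1ccnc1
Why: Silylation of the hindered tertiary alcohol with a silylimidazole should block retro-aldol cleavage of the β-alkoxide during the enolate chemistry of step 8.

Step 8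
Reactants: 16 trimethylsilyl ether of the spiro ketol
Product: 18 methyl 2-[(2S,5R,6S,9Z,10R)-10-{3-[(tert-butyldimethylsilyl)oxy]propyl}-9-{1-[(tert-butyldiphenylsilyl)oxy]propan-2-ylidene}-6-hydroxy-6-methyl-1-oxospiro[4.5]decan-2-yl]acetate, via silyl ether keto ester 17 (not isolated)
Conditions: LiN(iPr)2, THF, −78 °C; BrCH2CO2Me, DMPU, −78 → −40 °C; then citric acid, MeOH, 0 °C
Reagents that add atoms: methyl bromoacetate, COC(=O)CBr
Why: C11 is quaternary, so only the C14 enolate can form, and its SN2 alkylation should occur on the cyclopentanone face of the equatorial C6 hydrogen, anti to the equatorial C27 methyl on C10, which sets 14S (acetate arm cis to C6); mild acid then frees the tertiary alcohol.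

Step 9
Reactants: 18 keto ester with free C10 hydroxyl
Product: 20 cis-fused γ-lactone between C28 and O26 of the spiro core (2Z,6R,10S,11S,14S,26R; C1 OTBDPS, C3 OTBS, C10 OH), via dihydroxy ester 19 (not isolated)
Conditions: Me4NBH(OAc)3, MeCN–AcOH, −25 °C; then PPTS (cat.), CH2Cl2, rt
Reagents that add atoms: none
Why: In the Evans–Saksena reduction the C10 hydroxyl exchanges onto boron and delivers hydride to the face of C26 syn to C10, which should give the 26R alcohol trans to C10 and cis to the C14 acetate arm, and this cis γ-hydroxy ester lactonises.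

Step 10
Reactants: 21 6-methylhept-5-en-2-one
Product: 22 6-methylhepta-1,5-dien-2-yl trifluoromethanesulfonate
Conditions: LiN(iPr)2, THF, −78 °C; PhNTf2, −78 → 0 °C
Reagents that add atoms: N-phenylbis(trifluoromethanesulfonimide), O=S(=O)(N(c1ccccc1)S(=O)(=O)C(F)(F)F)C(F)(F)F
Why: Kinetic deprotonation at the methyl group and O-triflation of the enolate should give the terminal (1,1-disubstituted) enol triflate.

Step 11
Reactants: 22 6-methylhepta-1,5-dien-2-yl trifluoromethanesulfonate
Product: 23 (2E)-8-methyl-4-methylidenenona-2,7-dienal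
Conditions: acrolein, Pd(OAc)2 (5 mol%), PPh3 (10 mol%), Et3N, DMF, 60 °C
Reagents that add atoms: acrolein, C=CC=O
Why: Heck reaction of the alkenyl triflate with acrolein, in which syn-insertion and syn-β-hydride elimination should give the (E)-dienal.

Step 12
Reactants: 20 cis-fused γ-lactone; 23 (2E)-8-methyl-4-methylidenenona-2,7-dienal
Product: 24 β-hydroxy lactone (aldol adduct at C15, mixture of C15/C16 diastereomers)
Conditions: LiN(iPr)2 (2.2 equiv), THF, −78 °C; then 23, −78 °C; aq NH4Cl
Reagents that add atoms: none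
Why: Directed aldol addition of the lactone lithium enolate (the second equivalent of base covers the tertiary hydroxyl) to the non-enolisable dienal should be 1,2-selective, and the two new stereocentres are removed in step 13.

Step 13
Reactants: 24 β-hydroxy lactone
Product: 26 (15E,17E)-α-alkylidene lactone (2Z,6R,10S,11S,14S,26R; C1 OTBDPS, C3 OTBS), via allylic mesylate 25 (not isolated)
Conditions: MsCl, Et3N, CH2Cl2, 0 °C; then DBU, rt
Reagents that add atoms: none
Why: Mesylation of the secondary carbinol and E1cB elimination through the lactone enolate should give the conjugated alkylidene lactone as the thermodynamically preferred (E)-isomer, with C17 anti to the carbonyl and cis to C14.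

Step 14
Reactants: 26 bis-silylated alkylidene lactone
Product: 27 alkylidene lactone with free C1 and C3 hydroxyls
Conditions: Bu4NF, AcOH, THF, 0 °C → rt
Reagents that add atoms: none
Why: Fluoride cleaves both silyl ethers (desilylation), and acetic acid buffers the medium so that the lactone and the trienoate are not attacked.

Step 15
Reactants: 27 diol lactone
Product: 28 (2Z)-enal lactone
Conditions: MnO2, CH2Cl2, rt
Reagents that add atoms: none
Why: Chemoselective allylic oxidation: MnO2 oxidises only the allylic C1 alcohol, because the primary C3 and tertiary C10 hydroxyls are not activated and C28 is still tied up in the lactone.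

Step 16
Reactants: 28 (2Z)-enal lactone
Product: 30 28-deacetylbelamcandal, via lithium aminoalkoxide 29 (not isolated)
Conditions: LiN(OMe)Me (3.3 equiv, from MeNHOMe and n-BuLi), THF, −78 → −40 °C; iBu2AlH (6 equiv), −78 → 0 °C; aq potassium sodium tartrate (KNaC4H4O6)
Reagents that add atoms: none
Why: In situ protection of the aldehyde: the lithium amide adds to it to give a tetrahedral α-amino alkoxide that is inert to hydride while iBu2AlH reduces the lactone 1,2 to the C26/C28 diol, and aqueous work-up collapses the aminal to return the (2Z)-enal.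

**Compound list**

1 | prop-2-yn-1-ol | C#CCO | starting material
2 | 2-(2-bromoethyl)-2-methyl-1,3-dioxolane | CC1(CCBr)OCCO1 | starting material
3 | dilithium salt of prop-2-yn-1-ol (lithium 3-lithioprop-2-yn-1-olate) | [Li]C#CCO[Li] | intermediate
4 | 5-(2-methyl-1,3-dioxolan-2-yl)pent-2-yn-1-ol | OCC#CCCC1(C)OCCO1 | intermediate
5 | chelated alkenylmagnesium alkoxide (4-methyl-3-[2-(2-methyl-1,3-dioxolan-2-yl)ethyl]-2,5-dihydro-1,2-oxamagnesole) | CC1=C(CCC2(C)OCCO2)[Mg]OC1 | intermediate
6 | (2Z)-3-iodo-2-methyl-5-(2-methyl-1,3-dioxolan-2-yl)pent-2-en-1-ol | OC/C(C)=C(\I)CCC1(C)OCCO1 | intermediate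
7 | tert-butyl{[(2Z)-3-iodo-2-methyl-5-(2-methyl-1,3-dioxolan-2-yl)pent-2-en-1-yl]oxy}diphenylsilane | CC(C)(C)[Si](c1ccccc1)(c1ccccc1)OC/C(C)=C(\I)CCC1(C)OCCO1 | intermediate
8 | (2Z)-4-[(tert-butyldiphenylsilyl)oxy]-3-methyl-2-[2-(2-methyl-1,3-dioxolan-2-yl)ethyl]but-2-enal | CC(C)(C)[Si](c1ccccc1)(c1ccccc1)OC/C(C)=C(\C=O)CCC1(C)OCCO1 | intermediate
9 | 4-(cyclopent-1-en-1-yl)morpholine | C1CC=C(C1)N1CCOCC1 | starting material
10 | dienamine ketal: 4-{5-[(E)-alkylidene]cyclopent-1-en-1-yl}morpholine from 8 and 9 | CC(C)(C)[Si](c1ccccc1)(c1ccccc1)OC/C(C)=C(\C=C1/CCC=C1N1CCOCC1)CCC1(C)OCCO1 | intermediate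
11 | (2E)-2-{(2Z)-4-[(tert-butyldiphenylsilyl)oxy]-3-methyl-2-(3-oxobutyl)but-2-en-1-ylidene}cyclopentan-1-one | O=C1CCC/C1=C\C(CCC(C)=O)=C(\C)CO[Si](c1ccccc1)(c1ccccc1)C(C)(C)C | intermediate
12 | tert-butyl(3-iodopropoxy)dimethylsilane | CC(C)(C)[Si](C)(C)OCCCI | starting material
13 | bis{3-[(tert-butyldimethylsilyl)oxy]propyl}zinc | CC(C)(C)[Si](C)(C)OCCC[Zn]CCCO[Si](C)(C)C(C)(C)C | intermediate
14 | alkylzinc enolate of the (6R) conjugate adduct (C11=C26 enolate, C10 ketone still free) | CC(C)(C)[Si](C)(C)OCCC[Zn]OC1=C(CCC1)[C@H](CCCO[Si](C)(C)C(C)(C)C)/C(CCC(C)=O)=C(/C)CO[Si](c1ccccc1)(c1ccccc1)C(C)(C)C | intermediate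
15 | (5R,6S,9Z,10R)-10-{3-[(tert-butyldimethylsilyl)oxy]propyl}-9-{1-[(tert-butyldiphenylsilyl)oxy]propan-2-ylidene}-6-hydroxy-6-methylspiro[4.5]decan-1-one | O=C1CCC[C@]12[C@H](CCCO[Si](C)(C)C(C)(C)C)/C(=C(/C)CO[Si](c3ccccc3)(c3ccccc3)C(C)(C)C)CC[C@]2(C)O | intermediate
16 | (5R,6S,9Z,10R)-10-{3-[(tert-butyldimethylsilyl)oxy]propyl}-9-{1-[(tert-butyldiphenylsilyl)oxy]propan-2-ylidene}-6-methyl-6-[(trimethylsilyl)oxy]spiro[4.5]decan-1-one | O=C1CCC[C@]12[C@H](CCCO[Si](C)(C)C(C)(C)C)/C(=C(/C)CO[Si](c3ccccc3)(c3ccccc3)C(C)(C)C)CC[C@]2(C)O[Si](C)(C)C | intermediate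
17 | methyl 2-[(2S,5R,6S,9Z,10R)-…-6-methyl-1-oxo-6-[(trimethylsilyl)oxy]spiro[4.5]decan-2-yl]acetate (C14-alkylated silyl ether) | COC(=O)C[C@@H]1CC[C@]2([C@H](CCCO[Si](C)(C)C(C)(C)C)/C(=C(/C)CO[Si](c3ccccc3)(c3ccccc3)C(C)(C)C)CC[C@]2(C)O[Si](C)(C)C)C1=O | intermediate
18 | methyl 2-[(2S,5R,6S,9Z,10R)-10-{3-[(tert-butyldimethylsilyl)oxy]propyl}-9-{1-[(tert-butyldiphenylsilyl)oxy]propan-2-ylidene}-6-hydroxy-6-methyl-1-oxospiro[4.5]decan-2-yl]acetate | COC(=O)C[C@@H]1CC[C@]2([C@H](CCCO[Si](C)(C)C(C)(C)C)/C(=C(/C)CO[Si](c3ccccc3)(c3ccccc3)C(C)(C)C)CC[C@]2(C)O)C1=O | intermediate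
19 | methyl 2-[(1R,2S,5S,6S,9Z,10R)-10-{3-[(tert-butyldimethylsilyl)oxy]propyl}-9-{1-[(tert-butyldiphenylsilyl)oxy]propan-2-ylidene}-1,6-dihydroxy-6-methylspiro[4.5]decan-2-yl]acetate | COC(=O)C[C@@H]1CC[C@]2([C@H](CCCO[Si](C)(C)C(C)(C)C)/C(=C(/C)CO[Si](c3ccccc3)(c3ccccc3)C(C)(C)C)CC[C@]2(C)O)[C@@H]1O | intermediate
20 | cis-fused γ-lactone of 19 (C28 carbonyl to O26; 2Z,6R,10S,11S,14S,26R; C1 OTBDPS, C3 OTBS, C10 OH) | O=C1C[C@@H]2CC[C@]3([C@H](CCCO[Si](C)(C)C(C)(C)C)/C(=C(/C)CO[Si](c4ccccc4)(c4ccccc4)C(C)(C)C)CC[C@]3(C)O)[C@@H]2O1 | intermediate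
21 | 6-methylhept-5-en-2-one | CC(=O)CCC=C(C)C | starting material
22 | 6-methylhepta-1,5-dien-2-yl trifluoromethanesulfonate | C=C(OS(=O)(=O)C(F)(F)F)CCC=C(C)C | intermediate
23 | (2E)-8-methyl-4-methylidenenona-2,7-dienal | O=C/C=C/C(=C)CCC=C(C)C | intermediate
24 | aldol adduct of lactone 20 at C15 with dienal 23 (C16 carbinol; C15 and C16 unassigned, mixture) | O=C1C(C(O)/C=C/C(=C)CCC=C(C)C)[C@@H]2CC[C@]3([C@H](CCCO[Si](C)(C)C(C)(C)C)/C(=C(/C)CO[Si](c4ccccc4)(c4ccccc4)C(C)(C)C)CC[C@]3(C)O)[C@@H]2O1 | intermediate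
25 | C16 methanesulfonate of 24 | O=C1C(C(OS(C)(=O)=O)/C=C/C(=C)CCC=C(C)C)[C@@H]2CC[C@]3([C@H](CCCO[Si](C)(C)C(C)(C)C)/C(=C(/C)CO[Si](c4ccccc4)(c4ccccc4)C(C)(C)C)CC[C@]3(C)O)[C@@H]2O1 | intermediate
26 | (15E,17E)-α-alkylidene lactone (2Z,6R,10S,11S,14S,26R; C1 OTBDPS, C3 OTBS, C10 OH) | O=C1/C(=C/C=C/C(=C)CCC=C(C)C)[C@@H]2CC[C@]3([C@H](CCCO[Si](C)(C)C(C)(C)C)/C(=C(/C)CO[Si](c4ccccc4)(c4ccccc4)C(C)(C)C)CC[C@]3(C)O)[C@@H]2O1 | intermediate
27 | (15E,17E)-α-alkylidene lactone with free C1, C3 and C10 hydroxyls | O=C1/C(=C/C=C/C(=C)CCC=C(C)C)[C@@H]2CC[C@]3([C@H](CCCO)/C(=C(/C)CO)CC[C@]3(C)O)[C@@H]2O1 | intermediate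
28 | (2Z,15E,17E)-enal lactone (C1 aldehyde, C28/O26 lactone, free C3 and C10 hydroxyls) | O=C1/C(=C/C=C/C(=C)CCC=C(C)C)[C@@H]2CC[C@]3([C@H](CCCO)/C(=C(/C)C=O)CC[C@]3(C)O)[C@@H]2O1 | intermediate
29 | trilithium salt of 28 protected at C1 as the N-methoxy-N-methyl α-amino alkoxide (C3 and C10 lithium alkoxides) | O=C1/C(=C/C=C/C(=C)CCC=C(C)C)[C@@H]2CC[C@]3([C@H](CCCO[Li])/C(=C(/C)C(O[Li])N(C)OC)CC[C@]3(C)O[Li])[C@@H]2O1 | intermediate
30 | 28-deacetylbelamcandal (2Z,6R,10S,11S,14S,15E,17E,26R) | C=C(/C=C/C=C(/CO)[C@@H]1CC[C@]2([C@H](CCCO)/C(=C(/C)C=O)CC[C@]2(C)O)[C@@H]1O)CCC=C(C)C | target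

**Step count.** 16 steps in total; the longest linear sequence is 14 steps (steps 1–9 and 12–16), with the dienal 23 made in two steps alongside (steps 10 and 11).

**Steps most likely to fail**

Step 6. The ligand may give poor enantiofacial discrimination at C6 on this hindered exocyclic dienone, or the zinc enolate may be protonated before it closes. The fallback sets out from 11 and comes back at 15. Dienone 11 is treated with (E)-tert-butyldimethyl{[3-(4,4,5,5-tetramethyl-1,3,2-dioxaborolan-2-yl)prop-2-en-1-yl]oxy}silane under rhodium catalysis ([Rh(cod)Cl]2, BINAP of the antipode that gives 6R, KOH, dioxane–water, 80 °C). This is the rhodium tandem Hayashi–Miyaura addition–aldol cyclisation of keto-enones: an sp2 carbon is added at C6 under a catalyst class with established enantiocontrol, and the rhodium enolate closes onto the C10 ketone to give the alkenyl spiro ketol F1. Chemoselective hydrogenation of the 1,2-disubstituted alkene (RhCl(PPh3)3, H2, benzene; the tetrasubstituted C2=C7 alkene is inert) returns to 15.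

Step 8. The electrophile may not discriminate between the two faces at C14, or the β-silyloxy ketone may fragment by retro-aldol under base. The fallback sets out from 15 and comes back at 20, making C14–C15 after the reduction by a stereospecific intramolecular C–H insertion. Evans–Saksena reduction of 15 (Me4NBH(OAc)3, MeCN–AcOH) gives the anti-diol F2. The secondary C26 hydroxyl is acylated (BrCH2COBr, pyridine) to the bromoacetate F3, which is converted to the diazoacetate F4 (N,N'-ditosylhydrazine, DBU). The tertiary hydroxyl is silylated (1-(trimethylsilyl)imidazole) to give the silyl ether diazoacetate F5. Rh2(OAc)4 in CH2Cl2 then inserts the carbenoid into the only adjacent C–H bond (C14–H, since C11 is quaternary), which can only give the cis-fused silyl ether lactone F6. Citric acid in methanol removes the trimethylsilyl group and returns to 20.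

Step 16. The α-amino alkoxide may collapse under the aluminium hydride, so that the aldehyde is reduced, or the lithium amide may open the lactone. The fallback sets out from 28 and comes back at 30 with a discrete protecting group. Compound 28 is converted with HC(OMe)3 and PPTS in methanol to the dimethyl acetal lactone F7. iBu2AlH (CH2Cl2, −78 → 0 °C) reduces the lactone to the acetal tetraol F8. PPTS in acetone–water then releases the enal and returns to 30.

**Further compounds**

F1 | step 6 | alkenyl spiro ketol: 15 with an (E)-3-[(tert-butyldimethylsilyl)oxy]prop-1-enyl group at C6 | O=C1CCC[C@]12[C@H](/C=C/CO[Si](C)(C)C(C)(C)C)/C(=C(/C)CO[Si](c3ccccc3)(c3ccccc3)C(C)(C)C)CC[C@]2(C)O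
F2 | step 8 | anti-diol: 15 reduced at C26 (26R alcohol, C14 unsubstituted) | O[C@@H]1CCC[C@]12[C@H](CCCO[Si](C)(C)C(C)(C)C)/C(=C(/C)CO[Si](c3ccccc3)(c3ccccc3)C(C)(C)C)CC[C@]2(C)O
F3 | step 8 | bromoacetate of F2 at O26 | BrCC(=O)O[C@@H]1CCC[C@]12[C@H](CCCO[Si](C)(C)C(C)(C)C)/C(=C(/C)CO[Si](c3ccccc3)(c3ccccc3)C(C)(C)C)CC[C@]2(C)O
F4 | step 8 | diazoacetate of F2 at O26 | [N-]=[N+]=CC(=O)O[C@@H]1CCC[C@]12[C@H](CCCO[Si](C)(C)C(C)(C)C)/C(=C(/C)CO[Si](c3ccccc3)(c3ccccc3)C(C)(C)C)CC[C@]2(C)O
F5 | step 8 | diazoacetate F4 with the C10 hydroxyl as trimethylsilyl ether | [N-]=[N+]=CC(=O)O[C@@H]1CCC[C@]12[C@H](CCCO[Si](C)(C)C(C)(C)C)/C(=C(/C)CO[Si](c3ccccc3)(c3ccccc3)C(C)(C)C)CC[C@]2(C)O[Si](C)(C)C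
F6 | step 8 | trimethylsilyl ether of lactone 20 | O=C1C[C@@H]2CC[C@]3([C@H](CCCO[Si](C)(C)C(C)(C)C)/C(=C(/C)CO[Si](c4ccccc4)(c4ccccc4)C(C)(C)C)CC[C@]3(C)O[Si](C)(C)C)[C@@H]2O1
F7 | step 16 | dimethyl acetal of enal lactone 28 | O=C1/C(=C/C=C/C(=C)CCC=C(C)C)[C@@H]2CC[C@]3([C@H](CCCO)/C(=C(/C)C(OC)OC)CC[C@]3(C)O)[C@@H]2O1
F8 | step 16 | C1 dimethyl acetal of 28-deacetylbelamcandal (acetal tetraol) | C=C(/C=C/C=C(/CO)[C@@H]1CC[C@]2([C@H](CCCO)/C(=C(/C)C(OC)OC)CC[C@]2(C)O)[C@@H]1O)CCC=C(C)C
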